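The odds against a product are the fraction of the charge not standing as that product, divided by the fraction that does, and the reckoning below interpolates on them. This flask charges starting complex, incoming ligand and protic impurity; the dusk and autumn runs share its complex and ligand charges.

| flask | starting complex | incoming ligand | protic impurity | remark | time |
|---|---|---|---|---|---|
| dusk | 10 mM | 0.90 equiv | 6.7 mM | run made earlier |  |
| autumn | 10 mM | 0.90 equiv | 15 mM | run made earlier |  |
| summer | 5 mM | 0.90 equiv | 10 mM | run made earlier |  |
| flask | 10 mM | 0.900 equiv | 10.0 mM |  | 40 h |

- dusk (time / h: complex with one exchanged / %, complex with three exchanged / %): 5.00: 15.8, 0; 8.00: 19.5, 1.5; 15.0: 26.0, 0; 25.0: 24.4, 1.5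
- autumn (time / h: complex with one exchanged / %, complex with three exchanged / %): 5.00: 13.0, 0; 8.00: 16.7, 0; 15.0: 18.8, 1.6; 25.0: 18.2, 0
- summer (time / h: complex with one exchanged / %, complex with three exchanged / %): 5.00: 7.7, 0; 8.00: 11.0, 0.3; 15.0: 14.3, 0.7; 25.0: 16.2, 2.8

(each reading ± 1 percentage point)

- the best time, 40 h at the latest, for complex with one exchanged
- the amount of complex with one exchanged, in percent of the starting complex charged, at that time
- the first time at which complex with one exchanged reaches 6.7 %, in the same percent

- the numbers in the tables scatter with a standard deviation of 1 percentage point

Dusk, with impurity at 0.670 of the complex charge, reads highest at 26.0 % of complex with one exchanged. Autumn, at 1.50, reads highest at 18.8 %. The flask, at 1.00, should peak between these readings, each carrying the scatter of 1 point. Both runs read higher at 15.0 h than at 8.00 h and lower at 25.0 h, by 1.6 points and 0.6 points; those falls are of the size of the scatter, so the bracket on the flask's best time, from 8.00 h to 25.0 h, is a loose one. To tighten the peak, take ligand and impurity as rivals for starting complex, so that the odds against rise in a straight line with impurity. The readings give odds of 2.85 and 4.32, higher in autumn. The line gives the flask's odds against at its peak, 3.43, hence an estimated peak of 22.6 %.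

The forecast gives 22.5 % at 28 h, with 6.7 % reached at 1.9 h, and says “the maximum is broad and poorly defined”. Its amount lies inside the bracket on the peak; its time lies beyond the bracket on the time.

The flask gives 22.5 % at 18.4 h, inside both brackets, and reaches 6.7 % at 1.75 h. Its odds against are 3.44.

    starting complex + incoming ligand ⇌ leaving ligand + complex with one exchanged (K = 1.31, k = 0.00140 /M/s)
    complex with two exchanged + incoming ligand ⇌ leaving ligand + complex with three exchanged (K = 2.70, k = 0.00125 /M/s)
    protic impurity + starting complex → quenched substrate (k = 0.00248 /M/s)
    complex with one exchanged + incoming ligand ⇌ leaving ligand + complex with two exchanged (K = 3.40, k = 6.67 × 10⁻⁴ /M/s)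

At 5.89 h in the flask, protic impurity has a half-life of 15 h by its step with starting complex, while incoming ligand has 27 h by the forward rate of its exchange with starting complex alone, a factor of 1.77. At the best time, quenched substrate stands at 52.3 % of the complex charged, against 22.5 % of complex with one exchanged.

For a neighbour charged with 1.50 equiv of ligand, all else as in the flask, the rivalry reckoning shrinks the odds in proportion to the ligand charge, to 2.06, an estimated peak of 32.7 %. It gives 28.2 %, lower than reckoned.

(The data come from a simulation with constants of no real substance; scatter was added.)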